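**Retrosynthetic overview**

1. Target 21 comes from silyl ether 20 by cleavage of the O8–Si bond.
2. Feature used: in lactone ring B the atoms O2, C1(=O), C4 and C3 are the four atoms of a β-lactone, and the arene bond C8a–C4a of ring A lies between C1 and C4. Ring B is therefore cut at C1–C8a and C4–C4a (C1–C4 rejoined), which gives (R)-β-lactone 11 and 3-silyloxybenzyne 16 (from iodo triflate 14).
3. Lactone 11 comes from hydroxy acid 9 by carboxyl-activation lactonisation (C–O bond kept). Acid 9 comes from an acetate aldol of (R)-HYTRA 6 with dienal 5, which sets C3. Dienal 5 comes from tetradecanal 1 and phosphonate 2.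
4. Iodo triflate 14 comes from 2-iodoresorcinol 12 by monosilylation and triflation.
5. Ring order: ring A is bought, the four-membered lactone is closed in step 6, and it is expanded to ring B in step 9.

Key step: step 9

Assumption: doubly lithiated (R)-HYTRA is taken to add to dienal 5 with the facial sense it shows towards saturated and simple conjugated aldehydes, which corresponds to (3R) here.

**Route**

Step 1
Reactants: 1 tetradecanal; 2 triethyl 4-phosphonocrotonate
Product: 3 ethyl (2E,4E)-octadeca-2,4-dienoate
Conditions: LiN(SiMe3)2, THF, −78 → 0 °C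
Reagents that add atoms: none
Why: Vinylogous Horner–Wadsworth–Emmons olefination, in which the stabilised phosphonate anion reacts at the carbon next to phosphorus and should give the new C4=C5 bond E under thermodynamic control while the C2=C3 bond stays E; any (2E,4Z) isomer is removed by chromatography.

Step 2
Reactants: 3 ethyl (2E,4E)-octadeca-2,4-dienoate
Product: 4 (2E,4E)-octadeca-2,4-dien-1-ol
Conditions: iBu2AlH (2.2 equiv), CH2Cl2, −78 → 0 °C; aq. potassium sodium tartrate
Reagents that add atoms: none
Why: 1,2-Reduction of a conjugated ester by iBu2AlH, which should give the dienol without touching the diene.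

Step 3
Reactants: 4 (2E,4E)-octadeca-2,4-dien-1-ol
Product: 5 (2E,4E)-octadeca-2,4-dienal
Conditions: MnO2 (activated, excess), CH2Cl2, rt
Reagents that add atoms: none
Why: MnO2 oxidation of an allylic alcohol, selective for the dienylic position and expected to stop at the aldehyde without isomerising the double bonds.

Step 4
Reactants: 5 (2E,4E)-octadeca-2,4-dienal; 6 (R)-HYTRA, (1R)-2-hydroxy-1,2,2-triphenylethyl acetate
Product: 8 (1R)-2-hydroxy-1,2,2-triphenylethyl (3R,4E,6E)-3-hydroxyicosa-4,6-dienoate, via dilithiated (R)-HYTRA 7 (not isolated)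
Conditions: LiN(iPr)2 (2.1 equiv), THF, −78 → 0 °C; then 5, −100 °C; AcOH
Reagents that add atoms: none
Why: HYTRA acetate aldol (auxiliary-controlled addition of a chiral acetate enolate), in which the dianion 7 adds 1,2 to the aldehyde and the auxiliary stereocentre selects the face that gives the (3R) carbinol; the minor (3S) diastereomer should be removable by chromatography or crystallisation because the auxiliary is still attached.

Step 5
Reactants: 8 (1R)-2-hydroxy-1,2,2-triphenylethyl (3R,4E,6E)-3-hydroxyicosa-4,6-dienoate
Product: 9 (3R,4E,6E)-3-hydroxyicosa-4,6-dienoic acid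
Conditions: LiOH·H2O, THF/MeOH/H2O, 0 °C → rt; then cold 1 M HCl to pH 3
Reagents that add atoms: lithium hydroxide, [Li+].[OH-]
Why: Ester saponification by acyl–oxygen cleavage, which leaves the carbinol centre untouched and releases the diol auxiliary for recovery; the low temperature is meant to hold back retro-aldol cleavage and dehydration.

Step 6
Reactants: 9 (3R,4E,6E)-3-hydroxyicosa-4,6-dienoic acid
Product: 11 (4R)-4-[(1E,3E)-heptadeca-1,3-dien-1-yl]oxetan-2-one, via carboxylic benzenesulfonic mixed anhydride 10 (not isolated)
Conditions: PhSO2Cl (2 equiv), pyridine, 0 → 4 °C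
Reagents that add atoms: none
Why: β-Lactonisation by carboxyl activation, in which the carboxylate is converted into mixed anhydride 10 faster than the secondary alcohol is sulfonylated and the hydroxyl then closes on the acyl carbon (4-exo-trig), so the C3–O bond is not broken and the (R) centre becomes C4 of the lactone; the product is kept cold and used promptly because 4-alkenyl β-lactones lose CO2 on warming.

Step 7
Reactants: 12 2-iodoresorcinol (2-iodobenzene-1,3-diol)
Product: 13 2-iodo-3-(triisopropylsilyloxy)phenol
Conditions: TIPSCl (1.0 equiv), imidazole, DMF, 0 °C → rt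
Reagents that add atoms: triisopropylsilyl chloride, CC(C)[Si](Cl)(C(C)C)C(C)C
Why: Imidazole-mediated O-silylation of one of two equivalent phenols, a statistical reaction from which the monosilyl ether is separated from bis-ether and recovered diol; the bulky silyl group is chosen because it tolerates organolithium reagents and migrates slowly.

Step 8
Reactants: 13 2-iodo-3-(triisopropylsilyloxy)phenol
Product: 14 2-iodo-3-(triisopropylsilyloxy)phenyl trifluoromethanesulfonate
Conditions: Tf2O (1.2 equiv), pyridine, CH2Cl2, 0 °C
Reagents that add atoms: trifluoromethanesulfonic anhydride, O=S(=O)(OS(=O)(=O)C(F)(F)F)C(F)(F)F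
Why: O-Triflation of a phenol, which gives an ortho-iodoaryl triflate, a precursor that releases an aryne at −78 °C on iodine–lithium exchange.

Step 9
Reactants: 11 (4R)-4-[(1E,3E)-heptadeca-1,3-dien-1-yl]oxetan-2-one; 14 2-iodo-3-(triisopropylsilyloxy)phenyl trifluoromethanesulfonate
Product: 20 (3R)-3-[(1E,3E)-heptadeca-1,3-dien-1-yl]-8-(triisopropylsilyloxy)isochroman-1-one, via lithium enolate of the lactone 15 (not isolated), via 3-(triisopropylsilyloxy)benzyne 16 (not isolated), via ortho-lithiated 3-aryl lactone 17 (not isolated), via fused benzocyclobutene alkoxide 18 (not isolated), via C4-lithiated isochromanone 19 (not isolated)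
Conditions: lithium 2,2,6,6-tetramethylpiperidide (1.05 equiv), THF, −78 °C (11 added to the base); 14 (1.2 equiv), then n-BuLi (1.2 equiv, slow addition), −78 °C; AcOH/THF, −78 °C
Reagents that add atoms: none
Why: Proposed new method: the hindered amide base deprotonates 11 at C3 at −78 °C to enolate 15 (β-lactone enolates persist at this temperature and react at carbon trans to the C4 substituent), iodine–lithium exchange on 14 and loss of LiOTf release aryne 16, the enolate carbon adds to the aryne carbon meta to the silyloxy group to give aryllithium 17, this closes on the lactone carbonyl to alkoxide 18, and cleavage of the C–C bond shared by the two four-membered rings (directly, or by way of a benzocyclobutenone whose pendant alkoxide re-adds) gives the o-toluate-type dienolate 19, which the cold acetic acid quench protonates at C4. The closest known reactions are the acyl-alkylation of arynes by β-keto esters and malonates (insertion into the acyl–Cα bond), the [2+2] addition of ketene silyl acetals and the addition of lithium enolates to 3-alkoxybenzynes, and the alkoxide-induced opening of benzocyclobutenones to o-toluates; a lactone enolate has not been used in this way, and because its acyl and alkyl ends stay joined through the ring oxygen the insertion becomes a four- to six-membered ring expansion. Ring B is closed in two events, a 4-exo-trig attack of the aryl anion on the carbonyl and then fragmentation of the bicyclic alkoxide, driven by release of the strain of two four-membered rings and by formation of the conjugated dienolate. No stereocentre is created, since the C3–O2 bond of the product is the C4–O1 bond of 11 and is never broken, so the (R) configuration set in step 4 is carried through. The step needs regioselectivity (C4–C4a and C1–C8a, not the reverse), which the inductive effect of the silyloxy group should secure by directing the nucleophile to the distal aryne carbon and placing the aryl anion next to oxygen, and it needs chemoselectivity against β-elimination of 15 and E1cB opening of 19, which are held back by the temperature, by the poor overlap of the C–O bond with the carbanion orbital in both rings and by the cold proton quench. The tetramethylpiperidide base is chosen because neither it nor its amine adds readily to the aryne and because iodine–lithium exchange is far faster than metalation of that amine at −78 °C.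

Step 10
Reactants: 20 (3R)-3-[(1E,3E)-heptadeca-1,3-dien-1-yl]-8-(triisopropylsilyloxy)isochroman-1-one
Product: 21 (3R)-3-[(1E,3E)-heptadeca-1,3-dien-1-yl]-8-hydroxyisochroman-1-one
Conditions: Bu4NF (1.1 equiv), AcOH (1.2 equiv), THF, 0 °C
Reagents that add atoms: none
Why: Fluoride cleavage of an aryl silyl ether, buffered with acetic acid so that the medium stays non-basic and the lactone is not opened by elimination; the allylic C3–O bond and the diene are not affected.

**Compound list**

1 | tetradecanal | CCCCCCCCCCCCCC=O | starting material
2 | triethyl 4-phosphonocrotonate | CCOC(=O)/C=C/CP(=O)(OCC)OCC | starting material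
3 | ethyl (2E,4E)-octadeca-2,4-dienoate | CCCCCCCCCCCCC/C=C/C=C/C(=O)OCC | intermediate
4 | (2E,4E)-octadeca-2,4-dien-1-ol | CCCCCCCCCCCCC/C=C/C=C/CO | intermediate
5 | (2E,4E)-octadeca-2,4-dienal | CCCCCCCCCCCCC/C=C/C=C/C=O | intermediate
6 | (R)-HYTRA, (1R)-2-hydroxy-1,2,2-triphenylethyl acetate | CC(=O)O[C@H](c1ccccc1)C(O)(c1ccccc1)c1ccccc1 | starting material
7 | dilithiated (R)-HYTRA (lithium enolate and lithium alkoxide) | [Li+].[Li+].C=C([O-])O[C@H](c1ccccc1)C([O-])(c1ccccc1)c1ccccc1 | intermediate (not isolated)
8 | (1R)-2-hydroxy-1,2,2-triphenylethyl (3R,4E,6E)-3-hydroxyicosa-4,6-dienoate | CCCCCCCCCCCCC/C=C/C=C/[C@H](O)CC(=O)O[C@H](c1ccccc1)C(O)(c1ccccc1)c1ccccc1 | intermediate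
9 | (3R,4E,6E)-3-hydroxyicosa-4,6-dienoic acid | CCCCCCCCCCCCC/C=C/C=C/[C@H](O)CC(=O)O | intermediate
10 | (3R,4E,6E)-3-hydroxyicosa-4,6-dienoic benzenesulfonic anhydride | CCCCCCCCCCCCC/C=C/C=C/[C@H](O)CC(=O)OS(=O)(=O)c1ccccc1 | intermediate (not isolated)
11 | (4R)-4-[(1E,3E)-heptadeca-1,3-dien-1-yl]oxetan-2-one | CCCCCCCCCCCCC/C=C/C=C/[C@H]1CC(=O)O1 | intermediate
12 | 2-iodoresorcinol (2-iodobenzene-1,3-diol) | Oc1cccc(O)c1I | starting material
13 | 2-iodo-3-(triisopropylsilyloxy)phenol | CC(C)[Si](Oc1cccc(O)c1I)(C(C)C)C(C)C | intermediate
14 | 2-iodo-3-(triisopropylsilyloxy)phenyl trifluoromethanesulfonate | CC(C)[Si](Oc1cccc(OS(=O)(=O)C(F)(F)F)c1I)(C(C)C)C(C)C | intermediate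
15 | lithium enolate of 11 (lithium 4-dienyl-4H-oxet-2-olate, C4 configuration as in 11) | CCCCCCCCCCCCC/C=C/C=C/[C@H]1C=C([O-])O1.[Li+] | intermediate (not isolated)
16 | 3-(triisopropylsilyloxy)benzyne | CC(C)[Si](OC1=CC=CC#C1)(C(C)C)C(C)C | intermediate (not isolated)
17 | trans-4-dienyl-3-[2-lithio-3-(triisopropylsilyloxy)phenyl]oxetan-2-one (C4 configuration as in 11, aryl trans to the dienyl group) | CCCCCCCCCCCCC/C=C/C=C/[C@@H]1OC(=O)[C@H]1c2cccc(O[Si](C(C)C)(C(C)C)C(C)C)c2[Li] | intermediate (not isolated)
18 | lithium alkoxide of the cis-fused benzocyclobutene–oxetane adduct (aryl carbon ortho to the silyloxy group bonded to the former lactone carbonyl carbon) | CCCCCCCCCCCCC/C=C/C=C/[C@@H]1O[C@@]2([O-])c3c(O[Si](C(C)C)(C(C)C)C(C)C)cccc3[C@@H]12.[Li+] | intermediate (not isolated)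
19 | C4-lithiated (3R)-3-dienyl-8-(triisopropylsilyloxy)isochroman-1-one (o-toluate-type dienolate) | [Li+].CCCCCCCCCCCCC/C=C/C=C/[C@H]1[CH-]c2cccc(O[Si](C(C)C)(C(C)C)C(C)C)c2C(=O)O1 | intermediate (not isolated)
20 | (3R)-3-[(1E,3E)-heptadeca-1,3-dien-1-yl]-8-(triisopropylsilyloxy)isochroman-1-one | CCCCCCCCCCCCC/C=C/C=C/[C@H]1Cc2cccc(O[Si](C(C)C)(C(C)C)C(C)C)c2C(=O)O1 | intermediate
21 | (3R)-3-[(1E,3E)-heptadeca-1,3-dien-1-yl]-8-hydroxyisochroman-1-one | CCCCCCCCCCCCC/C=C/C=C/[C@H]1Cc2cccc(O)c2C(=O)O1 | target

**Step count**

Total steps: 10. Longest linear sequence: 8 steps (steps 1–6, 9 and 10); steps 7 and 8 form the second branch.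

**Steps most likely to fail**

1. Step 9, the step that goes beyond known chemistry. Possible failures are β-elimination or self-acylation of the lactone enolate, protonation of the aryl anion before it reaches the carbonyl (plain α-arylation), a second arylation of the dienolate, and E1cB ring opening before the quench. The fallback sets out from dienal 5 and returns at 20, using the known route from toluate anions and aldehydes to 3-substituted dihydroisocoumarins. Commercial ethyl 2-hydroxy-6-methylbenzoate is silylated (TIPSCl, imidazole, DMF) to ethyl 2-methyl-6-(triisopropylsilyloxy)benzoate F1. Lateral lithiation with LiN(iPr)2 in THF at −78 °C gives the benzylic lithium derivative of that ester F2, which adds 1,2 to 5. On warming, the alkoxide closes on the neighbouring ester to give racemic 3-[(1E,3E)-heptadeca-1,3-dien-1-yl]-8-(triisopropylsilyloxy)isochroman-1-one F3. Preparative chromatography on a chiral stationary phase then separates the (3R) enantiomer, which is 20.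

2. Step 6. Possible failures are sulfonylation of the dienylic hydroxyl followed by ionisation or elimination, and loss of CO2 from the lactone during isolation. The fallback sets out from dienal 5 and returns at 11 without passing through 8 and 9. Acetyl chloride and iPr2NEt generate ketene F4 in the flask. With O-trimethylsilylquinine (10 mol%) and LiClO4 in CH2Cl2/Et2O at −78 °C, the ketene should undergo the amine-catalysed, Lewis-acid-assisted [2+2] cycloaddition with the aldehyde carbonyl of 5 and close the lactone at low temperature under basic conditions. The quinine-derived catalyst is the pseudoenantiomer expected to give the (4R) lactone; if the sense proved opposite, the quinidine-derived catalyst would be used.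

3. Step 4. Possible failures are insufficient facial selectivity at the aldehyde and incomplete separation of the diastereomeric esters. The fallback sets out from dienal 5 and returns at 9. The lithium enolate of ethyl acetate (LiN(iPr)2, THF, −78 °C) adds to 5 to give racemic ethyl (4E,6E)-3-hydroxyicosa-4,6-dienoate F5. A Sharpless kinetic resolution (tBuOOH 0.6 equiv, Ti(OiPr)4, L-(+)-diisopropyl tartrate, 4 Å molecular sieves, CH2Cl2, −20 °C) should epoxidise the (3S) enantiomer at C4=C5 to ethyl (3S)-3-hydroxy-3-{(2S,3S)-3-[(1E)-pentadec-1-en-1-yl]oxiran-2-yl}propanoate F6. This should leave ethyl (3R,4E,6E)-3-hydroxyicosa-4,6-dienoate F7, which is saponified (LiOH, THF/H2O, 0 °C) to 9.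

**Further compounds**

F1 | step 9 | ethyl 2-methyl-6-(triisopropylsilyloxy)benzoate | CCOC(=O)c1c(C)cccc1O[Si](C(C)C)(C(C)C)C(C)C
F2 | step 9 | benzylic lithium derivative of ethyl 2-methyl-6-(triisopropylsilyloxy)benzoate | [Li+].[CH2-]c1cccc(O[Si](C(C)C)(C(C)C)C(C)C)c1C(=O)OCC
F3 | step 9 | racemic 3-[(1E,3E)-heptadeca-1,3-dien-1-yl]-8-(triisopropylsilyloxy)isochroman-1-one | CCCCCCCCCCCCC/C=C/C=C/C1Cc2cccc(O[Si](C(C)C)(C(C)C)C(C)C)c2C(=O)O1
F4 | step 6 | ketene | C=C=O
F5 | step 4 | racemic ethyl (4E,6E)-3-hydroxyicosa-4,6-dienoate | CCCCCCCCCCCCC/C=C/C=C/C(O)CC(=O)OCC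
F6 | step 4 | ethyl (3S)-3-hydroxy-3-{(2S,3S)-3-[(1E)-pentadec-1-en-1-yl]oxiran-2-yl}propanoate | CCCCCCCCCCCCC/C=C/[C@@H]1O[C@H]1[C@@H](O)CC(=O)OCC
F7 | step 4 | ethyl (3R,4E,6E)-3-hydroxyicosa-4,6-dienoate | CCCCCCCCCCCCC/C=C/C=C/[C@H](O)CC(=O)OCC
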